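## Retrosynthetic overview

1. Target 17 ⇐ aryl tosylate 16 by S–O cleavage; the tosylate is the element that steers the aryl–aryl bond.
2. 16 ⇐ acyclic 1,4-diol 14 in one flask: ring C (tetrahydrofuran) closes first by capture of the C7 benzylic cation by O9', the counterpart of quinone-methide trapping; ring D (eight-membered) then closes by oxidative C2–C2' aryl–aryl coupling.
3. 14 ⇐ γ-keto imide 13 by hydride reduction; 13 ⇐ oxidative 8–8' enolate heterocoupling of imide 9 with propiophenone 10.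
4. 9 ⇐ aldehyde 1 by tosylation, Meldrum's acid homologation and N-acylation of oxazolidinone 7.

Assumption: the SMILES defines no biaryl axis, so the axis is taken as the one the oxygen-bridged ring system enforces. Lignan numbering is used: ring B (trimethoxyphenyl) carries C7/C8/C9, ring A (phenol ring) carries C7'/C8'/C9'. Ts = 4-methylbenzenesulfonyl. The route is a proposal and has not been run.

## Route

Step 1
Reactants: 1 3-hydroxy-4,5-dimethoxybenzaldehyde
Product: 2 5-formyl-2,3-dimethoxyphenyl 4-methylbenzenesulfonate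
Conditions: TsCl (1.1 equiv), Et3N (1.5 equiv), DMAP (5 mol %), CH2Cl2, 0 °C → rt
Reagents that add atoms: 4-methylbenzenesulfonyl chloride (TsCl), Cc1ccc(cc1)S(=O)(=O)Cl
Why: O-sulfonylation of the phenol installs a base-, hydride- and oxidant-stable, electron-withdrawing group that later makes the ring A position para to it the less reactive one.

Step 2
Reactants: 2 5-formyl-2,3-dimethoxyphenyl 4-methylbenzenesulfonate; 3 Meldrum's acid
Product: 6 3-{3,4-dimethoxy-5-[(4-methylbenzenesulfonyl)oxy]phenyl}propanoic acid, via arylidene Meldrum's acid 4 (not isolated), via benzyl Meldrum's acid 5 (not isolated)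
Conditions: HCO2H/Et3N (5:2), 100 °C, 4 h; then aq. HCl
Reagents that add atoms: none
Why: One-pot Knoevenagel condensation, formate conjugate transfer hydrogenation and hydrolysis/decarboxylation gives the 3-arylpropanoic acid; no stereocenter is formed and the aryl tosylate tolerates the buffered medium.

Step 3
Reactants: 6 3-{3,4-dimethoxy-5-[(4-methylbenzenesulfonyl)oxy]phenyl}propanoic acid; 7 (4S)-4-benzyl-1,3-oxazolidin-2-one
Product: 9 (4S)-4-benzyl-3-(3-{3,4-dimethoxy-5-[(4-methylbenzenesulfonyl)oxy]phenyl}propanoyl)-1,3-oxazolidin-2-one, via mixed pivalic anhydride 8 (not isolated)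
Conditions: t-BuCOCl (1.05 equiv), Et3N (2.5 equiv), THF, −20 °C; then LiCl (1.1 equiv), 7, −20 °C → rt
Reagents that add atoms: none
Why: Mixed-anhydride N-acylation of the Evans oxazolidinone under LiCl/Et3N conditions attaches the auxiliary without strong base.

Step 4
Reactants: 9 (4S)-4-benzyl-3-(3-{3,4-dimethoxy-5-[(4-methylbenzenesulfonyl)oxy]phenyl}propanoyl)-1,3-oxazolidin-2-one; 10 1-(3,4,5-trimethoxyphenyl)propan-1-one
Product: 13 (4S)-4-benzyl-3-[(2R,3R)-2-({3,4-dimethoxy-5-[(4-methylbenzenesulfonyl)oxy]phenyl}methyl)-3-methyl-4-oxo-4-(3,4,5-trimethoxyphenyl)butanoyl]-1,3-oxazolidin-2-one, via imide lithium enolate 11 (not isolated), via ketone lithium enolate 12 (not isolated)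
Conditions: 9 (1.0 equiv), 10 (1.2 equiv), LiN(i-Pr)2 (2.2 equiv), THF, −78 °C, 30 min; then Fe(acac)3 (2.2 equiv, trivalent iron), −78 °C → rt; chromatography to remove the C8 epimer
Reagents that add atoms: none
Why: Oxidative enolate heterocoupling (one-electron oxidation of the mixed lithium enolates by trivalent iron) joins C8 and C8' in the manner of the biosynthetic 8–8' coupling; C8' (R) is set by bond formation on the face of the chelated Z-enolate opposite the auxiliary benzyl group, as in alkylations of such imides, whereas C8 forms with low selectivity (about 2:1 expected) and the (2R,3R) isomer is isolated by chromatography.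

Step 5
Reactants: 13 (4S)-4-benzyl-3-[(2R,3R)-2-({3,4-dimethoxy-5-[(4-methylbenzenesulfonyl)oxy]phenyl}methyl)-3-methyl-4-oxo-4-(3,4,5-trimethoxyphenyl)butanoyl]-1,3-oxazolidin-2-one
Product: 14 5-[(2R,3R)-4-hydroxy-2-(hydroxymethyl)-3-methyl-4-(3,4,5-trimethoxyphenyl)butyl]-2,3-dimethoxyphenyl 4-methylbenzenesulfonate (both C7 carbinol epimers)
Conditions: LiBH4 (4 equiv), MeOH (2 equiv), THF, 0 °C → rt
Reagents that add atoms: none
Why: Hydride reduction of the ketone and reductive cleavage of the N-acyl oxazolidinone (directly or through the γ-lactone) gives the 1,4-diol without touching C8, C8', the aryl tosylate or the methyl ethers; the C7 carbinol configuration is irrelevant because C7 is re-set in step 6.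

Step 6
Reactants: 14 5-[(2R,3R)-4-hydroxy-2-(hydroxymethyl)-3-methyl-4-(3,4,5-trimethoxyphenyl)butyl]-2,3-dimethoxyphenyl 4-methylbenzenesulfonate
Product: 16 (7R,8R,8'R)-3,4,5,4',5'-pentamethoxy-7,9'-epoxy-2,2'-cyclolignan-3'-yl 4-methylbenzenesulfonate, via tetrahydrofuran lignan 15 (not isolated)
Conditions: BF3·OEt2 (3 equiv), 4 Å MS, CH2Cl2, −40 → −10 °C, 30 min; then PhI(OCOCF3)2 (1.2 equiv), −40 °C, 1 h; aq. NaHCO3/Na2S2O3
Reagents that add atoms: none
Why: Proposed new method: BF3 ionizes either C7 epimer of the electron-rich benzylic carbinol to the 3,4,5-trimethoxybenzylic cation (the O-methylated counterpart of the biosynthetic quinone methide), which O9' captures 5-exo under reversible conditions to give the all-trans tetrahydrofuran 15 (7R, aryl trans to the C8 methyl and cis to the C8' benzyl group); PhI(OCOCF3)2/BF3 then oxidizes the more electron-rich ring B to its radical cation, which ring A attacks at C2', the position para to the C5' methoxy group and not para to the deactivating tosyloxy group, closing ring D with the axis fixed by the bridge; the closest known reaction types are the acid-mediated cyclodehydration of 1-aryl-1,4-diols to 2-aryltetrahydrofurans and the Kita-type non-phenolic oxidative biaryl coupling with PhI(OCOCF3)2/BF3·OEt2 used for dibenzocyclooctadiene lignans.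

Step 7
Reactants: 16 (7R,8R,8'R)-3,4,5,4',5'-pentamethoxy-7,9'-epoxy-2,2'-cyclolignan-3'-yl 4-methylbenzenesulfonate
Product: 17 (7R,8R,8'R)-3,4,5,4',5'-pentamethoxy-7,9'-epoxy-2,2'-cyclolignan-3'-ol (CNP0322364.1)
Conditions: KOH (10 equiv), MeOH/THF/H2O, 65 °C; then aq. NH4Cl
Reagents that add atoms: none
Why: Saponification of the aryl sulfonate (hydroxide attack at sulfur, S–O cleavage) frees the phenol, while the methyl ethers, the benzylic tetrahydrofuran and all stereocenters are inert to base.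

## Compound list

1 | 3-hydroxy-4,5-dimethoxybenzaldehyde | O=Cc1cc(O)c(OC)c(OC)c1 | starting material
2 | 5-formyl-2,3-dimethoxyphenyl 4-methylbenzenesulfonate | O=Cc1cc(OC)c(OC)c(OS(=O)(=O)c2ccc(C)cc2)c1 | intermediate
3 | Meldrum's acid (2,2-dimethyl-1,3-dioxane-4,6-dione) | CC1(C)OC(=O)CC(=O)O1 | starting material
4 | 5-[(2,2-dimethyl-4,6-dioxo-1,3-dioxan-5-ylidene)methyl]-2,3-dimethoxyphenyl 4-methylbenzenesulfonate | CC1(C)OC(=O)C(=Cc2cc(OC)c(OC)c(OS(=O)(=O)c3ccc(C)cc3)c2)C(=O)O1 | intermediate (not isolated)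
5 | 5-[(2,2-dimethyl-4,6-dioxo-1,3-dioxan-5-yl)methyl]-2,3-dimethoxyphenyl 4-methylbenzenesulfonate | CC1(C)OC(=O)C(Cc2cc(OC)c(OC)c(OS(=O)(=O)c3ccc(C)cc3)c2)C(=O)O1 | intermediate (not isolated)
6 | 3-{3,4-dimethoxy-5-[(4-methylbenzenesulfonyl)oxy]phenyl}propanoic acid | OC(=O)CCc1cc(OC)c(OC)c(OS(=O)(=O)c2ccc(C)cc2)c1 | intermediate
7 | (4S)-4-benzyl-1,3-oxazolidin-2-one | O=C1N[C@@H](Cc2ccccc2)CO1 | starting material
8 | 3-{3,4-dimethoxy-5-[(4-methylbenzenesulfonyl)oxy]phenyl}propanoic pivalic anhydride | CC(C)(C)C(=O)OC(=O)CCc1cc(OC)c(OC)c(OS(=O)(=O)c2ccc(C)cc2)c1 | intermediate (not isolated)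
9 | (4S)-4-benzyl-3-(3-{3,4-dimethoxy-5-[(4-methylbenzenesulfonyl)oxy]phenyl}propanoyl)-1,3-oxazolidin-2-one | O=C(CCc1cc(OC)c(OC)c(OS(=O)(=O)c2ccc(C)cc2)c1)N1[C@@H](Cc2ccccc2)COC1=O | intermediate
10 | 1-(3,4,5-trimethoxyphenyl)propan-1-one | CCC(=O)c1cc(OC)c(OC)c(OC)c1 | starting material
11 | lithium (Z)-enolate of imide 9 | [Li+].[O-]/C(=C\Cc1cc(OC)c(OC)c(OS(=O)(=O)c2ccc(C)cc2)c1)N1[C@@H](Cc2ccccc2)COC1=O | intermediate (not isolated)
12 | lithium (Z)-1-(3,4,5-trimethoxyphenyl)prop-1-en-1-olate | [Li+].[O-]/C(=C\C)c1cc(OC)c(OC)c(OC)c1 | intermediate (not isolated)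
13 | (4S)-4-benzyl-3-[(2R,3R)-2-({3,4-dimethoxy-5-[(4-methylbenzenesulfonyl)oxy]phenyl}methyl)-3-methyl-4-oxo-4-(3,4,5-trimethoxyphenyl)butanoyl]-1,3-oxazolidin-2-one | O=C(N1[C@@H](Cc2ccccc2)COC1=O)[C@H](Cc1cc(OC)c(OC)c(OS(=O)(=O)c2ccc(C)cc2)c1)[C@@H](C)C(=O)c1cc(OC)c(OC)c(OC)c1 | intermediate
14 | 5-[(2R,3R)-4-hydroxy-2-(hydroxymethyl)-3-methyl-4-(3,4,5-trimethoxyphenyl)butyl]-2,3-dimethoxyphenyl 4-methylbenzenesulfonate (both C7 carbinol epimers) | OC[C@H](Cc1cc(OC)c(OC)c(OS(=O)(=O)c2ccc(C)cc2)c1)[C@@H](C)C(O)c1cc(OC)c(OC)c(OC)c1 | intermediate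
15 | 5-{[(3R,4R,5R)-4-methyl-5-(3,4,5-trimethoxyphenyl)oxolan-3-yl]methyl}-2,3-dimethoxyphenyl 4-methylbenzenesulfonate | COc1cc(cc(OC)c1OC)[C@@H]1OC[C@H](Cc2cc(OC)c(OC)c(OS(=O)(=O)c3ccc(C)cc3)c2)[C@H]1C | intermediate (not isolated)
16 | (7R,8R,8'R)-3,4,5,4',5'-pentamethoxy-7,9'-epoxy-2,2'-cyclolignan-3'-yl 4-methylbenzenesulfonate (O-tosyl target) | COc1cc2c(c(OS(=O)(=O)c3ccc(C)cc3)c1OC)-c1c(cc(OC)c(OC)c1OC)[C@@H]1OC[C@H](C2)[C@H]1C | intermediate
17 | (7R,8R,8'R)-3,4,5,4',5'-pentamethoxy-7,9'-epoxy-2,2'-cyclolignan-3'-ol (CNP0322364.1) | COc1cc2c(c(O)c1OC)-c1c(cc(OC)c(OC)c1OC)[C@@H]1OC[C@H](C2)[C@H]1C | target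

## Step count and risks

Total steps: 7. Longest linear sequence: 7 (from 1).

Three steps most likely to fail:

**Step 6 (two-ring cascade).** The C7 cation may instead be captured by ring A (aryltetralin), and the transannular aryl–aryl coupling may be slow or may take the ring A position para to the tosyloxy group. The fallback replaces the dehydrogenative coupling by a reductive coupling of pre-placed halides. It sets out from 15, isolated by quenching step 6 after the BF3 stage. NBS (2.1 equiv, MeCN, 0 °C) brominates the only free position of ring B and the ring A position para to methoxy, giving 2-bromo-3-{[(3R,4R,5R)-5-(2-bromo-3,4,5-trimethoxyphenyl)-4-methyloxolan-3-yl]methyl}-5,6-dimethoxyphenyl 4-methylbenzenesulfonate F1. Intramolecular reductive aryl–aryl coupling with Ni(cod)2 (zerovalent nickel) and 2,2'-bipyridine in DMF at 50 °C then closes ring D, and the route is rejoined at 16.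

**Step 4 (heterocoupling).** Homodimers, modest yield and the poor control of C8 are the weak points. If the facial sense at C8' turns out opposite to the alkylation model, the enantiomeric auxiliary is used. The fallback gives up the oxidative coupling and sets C8 by asymmetric hydrogenation and C8' by lactone alkylation. It sets out from 10 and 2.
- Ketone 10 is condensed with glyoxylic acid (AcOH, cat. H2SO4, 100 °C) to (E)-3-methyl-4-oxo-4-(3,4,5-trimethoxyphenyl)but-2-enoic acid F2.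
- Hydrogenation over Ru(OAc)2(BINAP) (divalent ruthenium, the ligand antipode that gives the 3R acid) gives (3R)-3-methyl-4-oxo-4-(3,4,5-trimethoxyphenyl)butanoic acid F3.
- NaBH4 and then TsOH give (4R)-4-methyl-5-(3,4,5-trimethoxyphenyl)oxolan-2-one F4 as both C5 epimers.
- Aldehyde 2 is reduced (NaBH4) to 5-(hydroxymethyl)-2,3-dimethoxyphenyl 4-methylbenzenesulfonate F5 and brominated (PBr3) to 5-(bromomethyl)-2,3-dimethoxyphenyl 4-methylbenzenesulfonate F6.
- The lithium enolate of F4 (LiN(SiMe3)2, THF, −78 °C) is alkylated by F6 trans to the C4 methyl group to give 2,3-dimethoxy-5-{[(3R,4R)-4-methyl-2-oxo-5-(3,4,5-trimethoxyphenyl)oxolan-3-yl]methyl}phenyl 4-methylbenzenesulfonate F7.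
- LiBH4 opens F7 to diol 14, where the route resumes; the C7 epimers again converge in step 6.

**Step 7 (detosylation).** The tosylate in 16 is flanked by the biaryl bond and a methoxy group and may resist hydroxide. The fallback exchanges the protecting group before ring D exists. It sets out from 15. KOH/MeOH cleaves the unhindered tosylate to 5-{[(3R,4R,5R)-4-methyl-5-(3,4,5-trimethoxyphenyl)oxolan-3-yl]methyl}-2,3-dimethoxyphenol F8. Ac2O/pyridine gives 5-{[(3R,4R,5R)-4-methyl-5-(3,4,5-trimethoxyphenyl)oxolan-3-yl]methyl}-2,3-dimethoxyphenyl acetate F9. PhI(OCOCF3)2/BF3·OEt2 (CH2Cl2, −40 °C) couples it, the acetoxy group directing as the tosyloxy group does, to (7R,8R,8'R)-3,4,5,4',5'-pentamethoxy-7,9'-epoxy-2,2'-cyclolignan-3'-yl acetate F10. K2CO3/MeOH at rt then gives 17.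

Further compounds
F1 | step 6 | 2-bromo-3-{[(3R,4R,5R)-5-(2-bromo-3,4,5-trimethoxyphenyl)-4-methyloxolan-3-yl]methyl}-5,6-dimethoxyphenyl 4-methylbenzenesulfonate | COc1cc(c(Br)c(OC)c1OC)[C@@H]1OC[C@H](Cc2cc(OC)c(OC)c(OS(=O)(=O)c3ccc(C)cc3)c2Br)[C@H]1C
F2 | step 4 | (E)-3-methyl-4-oxo-4-(3,4,5-trimethoxyphenyl)but-2-enoic acid | OC(=O)/C=C(\C)C(=O)c1cc(OC)c(OC)c(OC)c1
F3 | step 4 | (3R)-3-methyl-4-oxo-4-(3,4,5-trimethoxyphenyl)butanoic acid | OC(=O)C[C@@H](C)C(=O)c1cc(OC)c(OC)c(OC)c1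
F4 | step 4 | (4R)-4-methyl-5-(3,4,5-trimethoxyphenyl)oxolan-2-one (both C5 epimers) | O=C1C[C@@H](C)C(O1)c1cc(OC)c(OC)c(OC)c1
F5 | step 4 | 5-(hydroxymethyl)-2,3-dimethoxyphenyl 4-methylbenzenesulfonate | OCc1cc(OC)c(OC)c(OS(=O)(=O)c2ccc(C)cc2)c1
F6 | step 4 | 5-(bromomethyl)-2,3-dimethoxyphenyl 4-methylbenzenesulfonate | BrCc1cc(OC)c(OC)c(OS(=O)(=O)c2ccc(C)cc2)c1
F7 | step 4 | 2,3-dimethoxy-5-{[(3R,4R)-4-methyl-2-oxo-5-(3,4,5-trimethoxyphenyl)oxolan-3-yl]methyl}phenyl 4-methylbenzenesulfonate (both C5 epimers) | O=C1[C@H](Cc2cc(OC)c(OC)c(OS(=O)(=O)c3ccc(C)cc3)c2)[C@@H](C)C(O1)c1cc(OC)c(OC)c(OC)c1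
F8 | step 7 | 5-{[(3R,4R,5R)-4-methyl-5-(3,4,5-trimethoxyphenyl)oxolan-3-yl]methyl}-2,3-dimethoxyphenol | COc1cc(cc(OC)c1OC)[C@@H]1OC[C@H](Cc2cc(OC)c(OC)c(O)c2)[C@H]1C
F9 | step 7 | 5-{[(3R,4R,5R)-4-methyl-5-(3,4,5-trimethoxyphenyl)oxolan-3-yl]methyl}-2,3-dimethoxyphenyl acetate | COc1cc(cc(OC)c1OC)[C@@H]1OC[C@H](Cc2cc(OC)c(OC)c(OC(C)=O)c2)[C@H]1C
F10 | step 7 | (7R,8R,8'R)-3,4,5,4',5'-pentamethoxy-7,9'-epoxy-2,2'-cyclolignan-3'-yl acetate | COc1cc2c(c(OC(C)=O)c1OC)-c1c(cc(OC)c(OC)c1OC)[C@@H]1OC[C@H](C2)[C@H]1C
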